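(The runs come from a simulation with made-up constants; scatter was added.)

Count the D that a flask makes per hour against the J, G and Z present, taking G + Z + J -> Z + D as the step that makes it.

the same everywhere: Z 12 mol%

|  | J | Q | G | remark | time |
|---|---|---|---|---|---|
| south-east | 12 mM | 12 mM | 2 equiv | run made earlier |  |
| west | 48 mM | 48 mM | 2 equiv | run made earlier |  |
| north-east | 24 mM | 24 mM | 3 equiv | run made earlier |  |
| flask | 24 mM | 24 mM | 2.00 equiv |  | 4.0 h |

- south-east (time / h: J / %, Q / %, D / %): 0.417: 49, 51, 0; 0.833: 50, 49, 2; 2.00: 50, 48, 0; 5.00: 48, 48, 2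
- west (time / h: J / %, Q / %, D / %): 0.667: 41, 48, 7; 1.50: 38, 51, 14; 3.00: 37, 42, 23; 5.00: 31, 38, 31
- north-east (time / h: J / %, Q / %, D / %): 0.667: 47, 50, 3; 1.50: 45, 52, 4; 3.00: 42, 45, 12; 5.00: 39, 45, 13

(readings scatter by 1.5 percentage points)

- Z is single-handed; J and Q are mirror images of each other, charged as a racemate, each of them at the stated concentration
- candidate steps: G + Z + J -> Z + D; G + Z + Q -> Z + X; J <-> Q; 2 G -> L; 2 Z -> E
- an excess is the difference of the two amounts in percent of their sum
- an excess is below zero if the other one leads

* part of the J and Q charged together that has reacted at 4.0 h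
* excess of D over X in the product at 4.0 h
* excess of Q over J among what is left of the two at 4.0 h

At the end of the west run, J, Q and D add to 100 %, so X stays within the scatter and I count c as D. That run makes 31 % of D in 5.00 h. Midway through, J reads about 40.5 % and G about 81.1 mM, with Z charged at 5.76 mM. Dividing the D per hour by these three gives the west constant k_w, a third-order rate constant read from the run, 328 /M²/h. For the north-east run it gives 14.5 % of D, and the reading is 13 %.

In the new flask, G at 48.0 mM and Z at 2.88 mM give a pseudo-first-order constant for J of 0.0453 /h. With J held at its charge, that makes 9.06 % of D. Holding J and G at their charges is the weak link, so I put this answer back in. In the west run J bore 61.3 % of the loss, so the mean J of the new flask is 47.2 % and its mean G is 45.8 mM. My c is therefore 8.17 %.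

The forecast gives c 6.5 %, eP 93 % and eS 3 %, and it grounds its c on the line that “The rate of making D climbs steeply with concentration”. My c is higher than its c.

    G + Z + J → Z + D (k = 410 /M²/h)
    G + Z + Q → Z + X (k = 3.00 /M²/h)
    J ⇌ Q (k = 0.310 /h)
    2 G → L (k = 0.0670 /M/h)
    2 Z → E (k = 5.40 /M/h)

The new flask gives c 9.39 %, eP 98.5 % and eS 3.51 %, so the forecast's eP stands 5.5 percentage points low. At 4.00 h, Z stands at 88.9 % of its charge and E at 11.1 %, and with the step joining two Z struck out, c is 9.89 %. The flask's c is 1.15 times what k_w gave.

In a neighbour flask with G at 0.800 equiv, the same two rounds with k_w give 3.62 %, then 3.38 %, and that ratio makes it 3.89 %. The computed c there is 3.95 %.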